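Atom labels used throughout: 2,3-dihydrobenzofuran numbering (O1, C2, C3, C3a, C4 to C7, C7a); ring A is the fused benzene ring, ring C the 4-hydroxy-3,5-dimethoxyphenyl ring on C2, and C9 the CH2O carbon on C3.

## Analysis of the target

Target 34 is a 2-aryl-2,3-dihydrobenzofuran neolignan. Ring A carries O1 on C7a, a methoxy group on C7, the C3 carbon on C3a and an (E)-3-acyloxyprop-1-enyl chain on C5; C2 carries ring C and C3 carries C9. There are two stereocentres, C2 (S) and C3 (R), adjacent and trans on the five-membered ring; trans is the more stable arrangement, so the real task is the absolute sense. Both primary oxygens (on C9 and at the end of the C5 chain) are acylated by 4-hydroxybenzoic acid, and three phenols are free. The sensitive points are the allylic ester (a cinnamyl ester whose arene has O1 para to the chain, so it ionises easily with acid or zerovalent palladium), the benzylic C2–O1 ether of an electron-rich arene, and both esters towards hydroxide or alkoxide. The difficulty lies in the 1,2,3,5-tetrasubstituted ring A with four different substituents, in the trans pair in one absolute sense, and in freeing three phenols last without touching the esters. The strategy rests on one feature: C7a and C3a are neighbours on ring A, one bearing O1 and the other C3, which is the pattern left when an oxygen nucleophile and a carbon acceptor add across an aryne. The oxygen on C7, next to C7a, can be carried through that step as a boronate, and a boronate beside an aryne steers the nucleophile to the adjacent carbon.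

## Retrosynthetic reasoning

**34 to 32.** The three phenols are masked as methoxymethyl ethers in 32 (the tris-MOM diester), so only three acetal O–CH2 bonds are cut in the last step. One protecting group class for all three phenols allows a single, nearly neutral unmasking that spares the cinnamyl ester and the C2–O1 ether.

**32 to 28 and 31.** Both ester C–O bonds are cut at once, giving diol 28 (C9–OH and the allylic alcohol) and two equivalents of acid 31 (4-(methoxymethoxy)benzoic acid). Acylating last keeps the esters away from the basic and palladium-mediated steps, where a cinnamyl ester would ionise.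

**28 to 24 and 27.** The C5–vinyl bond is cut, giving arylboronate 24 and (E)-3-iodoprop-2-en-1-ol 27. The alkene geometry is then fixed in a small fragment and transferred with retention.

**24 to 21.** The C5–B bond is traced back to C5–H of alcohol 21. C5–H is the only ring hydrogen with no ortho substituent, so a sterically governed C–H borylation can find it. Electrophilic substitution was not chosen because ring C is the more activated arene.

**21 to 20, 19 and 18.** The C9 oxygen is traced back to silicon (silane 20) and the C7 methoxy group to a phenol (19) and then to a boronate (18). The two heteroatoms are exchanged in separate steps so that the C7 oxygen can be methylated before the C9 oxygen exists. This leaves C9–OH as the only hydroxyl to be acylated later.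

**18 to 8 and 13 (key disconnection).** O1–C7a and C3a–C3 are cut together, giving the achiral aryne precursor 8 (boronate, trimethylsilyl and triflate on three adjacent carbons) and the enantioenriched allylic alcohol 13 (an E-vinylsilane). In the forward direction the alkoxide of 13 must add to the aryne carbon next to boron. The aryl anion left on the other carbon must then close the ring onto the vinylsilane before anything protonates it. C2 comes unchanged from 13; C3 is set in the ring closure.

**13 to 12, and 12 to 10 and 11; 10 to 9.** The E-vinylsilane is traced to propargylic alcohol 12, since alkoxide-directed trans-hydroalumination gives the E isomer with silicon already on the terminal carbon. Hydrosilylation of a terminal alkyne was avoided because its regiochemistry is less certain. Cutting the carbinol–alkyne bond of 12 gives aldehyde 10 and silylalkyne 11, joined by a catalytic asymmetric alkynylation; 10 is syringaldehyde 9 with its phenol masked.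

**8 to 6, 5, 2 and 1.** The triflate is traced to a carbamate-protected phenol (6), the boronate to a bromide (5), and the trimethylsilyl group to a C–H flanked by the carbamate and the bromine (2). This leads back to 3-bromophenol 1.

**27 to 26 and 25; 31 to 29.** The vinyl iodide comes from vinylstannane 26, made by hydrostannylation of propargyl alcohol 25. Acid 31 comes from 4-hydroxybenzoic acid 29.

## Alternatives that were turned down

**Alternative 1:** Ring A is built last. C3a–C4 and C7a–C7 are cut, leaving the trans lactone A1, which already holds O1, C2, C3, C3a and C7a with both stereocentres, and the bromopyrone ester A2. In the forward step A1 is converted to its O-silyl enolate, which adds across the pyrone diene (C3a to the carbon next to the pyrone oxygen, C7a to the carbon bearing bromine). CO2 and then silanol are lost to give arene A3.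
- For: the trans pair is fixed on a saturated ring before the key step, and C5 and C7 both arrive functionalised, so no late C–H borylation is needed. On both points it is stronger than the chosen route.
- Against: after CO2 is lost, aromatisation can expel either silanol or the ring oxygen O1, and the second path opens the dihydrofuran. A1 needs its own enantioselective synthesis with two stereocentres. The C5 ester of A3 needs several redox and olefination steps to become the allylic alcohol, and the C7 bromide still has to become a methoxy group.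
- Comparison: the chosen strategy offers in return a shorter, convergent assembly from one catalytically made stereocentre.

**Alternative 2:** The C2–C3 bond is cut. The aryldiazoacetate A4 is decomposed by Rh2(R-PTTL)4 (dirhodium tetrakis[N-phthaloyl-(R)-tert-leucinate], a divalent rhodium carboxylate). The carbene carbon C3 inserts into a benzylic C–H bond of the OCH2Ar group and gives the cis ester A5.
- For: this is the strongest alternative on precedent. One catalyst sets both centres, C7–OMe and a C5 bromide are present from the start, and the total count is probably lower.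
- Against: the ester comes out cis and must be epimerised at C3 through its enolate. That enolate is beta to O1, so an E1cB opening of the ring that would erase C2 has to be avoided. The C5 bromide still needs a coupling that installs the allylic alcohol, and a diazo compound has to be made and handled.
- Comparison: the chosen strategy gives the trans isomer directly, forms both ring bonds in one convergent operation, and needs no diazo intermediate. Its price is an unprecedented key step.

**Alternative 3:** O1–C7a is cut. The iodo alcohol A6, with both stereocentres in place, is deprotonated and cyclised with CuI (monovalent copper), 1,10-phenanthroline and Cs2CO3 to give A7.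
- For: the ring closure is a reliable reaction type and cannot disturb C2, because no bond at the carbinol carbon is broken. On the reliability of the key step it is stronger than the chosen route.
- Against: both stereocentres of A6 must be set on an open chain by auxiliary or aldol chemistry followed by redox adjustments. The iodide is flanked by a methoxy group and a branched alkyl group. A hot benzylic alkoxide may dehydrogenate or eliminate. A7 lacks a C5 handle, so the same late borylation is needed as in the chosen route.
- Comparison: the chosen strategy forms two bonds, the ring and one stereocentre in the step where this alternative forms one bond, and it reaches its precursors in fewer steps.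

Key step: step 8

Remark on the chemistry: the sense of the zinc–ProPhenol alkynylation is fixed by the ligand antipode. The antipode that gives Si-face addition to aldehyde 10 is meant, and the configuration of 12 is to be confirmed through its MTPA esters. Silylalkyne 11 is taken as a commercial reagent.

## Route

Step 1
Reactants: 1 3-bromophenol
Product: 2 3-bromophenyl N-(propan-2-yl)carbamate
Conditions: i-PrNCO, Et3N (cat.), CH2Cl2, rt
Reagents that add atoms: isopropyl isocyanate, CC(C)N=C=O
Why: Amine-catalysed addition of the phenol to the isocyanate (carbamoylation) installs a directing group that can later be removed under mild base.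

Step 2
Reactants: 2 3-bromophenyl N-(propan-2-yl)carbamate
Product: 5 3-bromo-2-(trimethylsilyl)phenyl N-(propan-2-yl)carbamate, via N-silyl carbamate 3 (not isolated), via C-silylated N-silyl carbamate 4 (not isolated)
Conditions: TBSOTf, TMEDA, Et2O, 0 °C to rt; then Me3SiCl, LiN(i-Pr)2, THF, −78 °C; aq. NaHSO4
Reagents that add atoms: chlorotrimethylsilane, C[Si](C)(C)Cl
Why: Directed ortho-metalation: the N-silylated carbamate and the bromine together acidify the C–H between them, a lithium amide is used so that bromine–lithium exchange cannot compete, and Me3SiCl present in the flask traps the aryllithium before it can lose LiBr; the N–Si bond is hydrolysed on acidic work-up.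

Step 3
Reactants: 5 3-bromo-2-(trimethylsilyl)phenyl N-(propan-2-yl)carbamate
Product: 6 3-(4,4,5,5-tetramethyl-1,3,2-dioxaborolan-2-yl)-2-(trimethylsilyl)phenyl N-(propan-2-yl)carbamate
Conditions: B2pin2, PdCl2(dppf) (cat.), KOAc, 1,4-dioxane, 90 °C
Reagents that add atoms: bis(pinacolato)diboron, CC1(C)OB(OC1(C)C)B1OC(C)(C)C(C)(C)O1
Why: Miyaura borylation of the aryl bromide; acetate is too weak a base to cleave the carbamate or the C–Si bond, and aryl carbamates do not add oxidatively to palladium under these conditions.

Step 4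
Reactants: 6 3-(4,4,5,5-tetramethyl-1,3,2-dioxaborolan-2-yl)-2-(trimethylsilyl)phenyl N-(propan-2-yl)carbamate
Product: 8 3-(4,4,5,5-tetramethyl-1,3,2-dioxaborolan-2-yl)-2-(trimethylsilyl)phenyl trifluoromethanesulfonate, via phenol 7 (not isolated)
Conditions: Et2NH, DBU, MeCN, 40 °C; then PhNTf2, rt
Reagents that add atoms: N-phenylbis(trifluoromethanesulfonimide), O=S(=O)(N(c1ccccc1)S(=O)(=O)C(F)(F)F)C(F)(F)F
Why: The N–H carbamate is cleaved by an E1cB elimination to the phenoxide and isopropyl isocyanate, which diethylamine traps as a urea, and the phenoxide is triflated in the same flask; no fluoride is present, so the silyl triflate and the boronate survive.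

Step 5
Reactants: 9 syringaldehyde (4-hydroxy-3,5-dimethoxybenzaldehyde)
Product: 10 3,5-dimethoxy-4-(methoxymethoxy)benzaldehyde
Conditions: MOMCl, i-Pr2NEt, CH2Cl2, 0 °C to rt
Reagents that add atoms: chloromethyl methyl ether, COCCl
Why: O-alkylation of the phenol gives a methoxymethyl ether that tolerates hydride, KH, fluoride, peroxide and palladium and, unlike a silyl ether, is not cleaved by CsF in step 8.

Step 6
Reactants: 10 3,5-dimethoxy-4-(methoxymethoxy)benzaldehyde; 11 ethynyl(dimethyl)phenylsilane
Product: 12 (R)-3-[dimethyl(phenyl)silyl]-1-[3,5-dimethoxy-4-(methoxymethoxy)phenyl]prop-2-yn-1-ol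
Conditions: Me2Zn, ProPhenol ligand (2,6-bis{[2-(hydroxydiphenylmethyl)pyrrolidin-1-yl]methyl}-4-methylphenol, antipode for Si-face addition, 20 mol%), Ph3P=O (40 mol%), toluene, 0 °C
Reagents that add atoms: none
Why: Catalytic asymmetric alkynylation of an aromatic aldehyde by a zinc alkynylide held in a chiral dinuclear zinc complex; the ligand directs the alkynyl group to the Si face and so sets the carbinol centre that becomes C2 (the descriptor is R here only because the silylalkynyl group outranks the aryl group).

Step 7
Reactants: 12 (R)-3-[dimethyl(phenyl)silyl]-1-[3,5-dimethoxy-4-(methoxymethoxy)phenyl]prop-2-yn-1-ol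
Product: 13 (S,E)-3-[dimethyl(phenyl)silyl]-1-[3,5-dimethoxy-4-(methoxymethoxy)phenyl]prop-2-en-1-ol
Conditions: NaAlH2(OCH2CH2OMe)2, THF, 0 °C to rt; aq. sodium potassium tartrate
Reagents that add atoms: none
Why: Alkoxide-directed trans-hydroalumination of the propargylic alcohol followed by protonolysis of the vinyl–aluminium bond gives the E-vinylsilane only; the carbinol centre is not touched and its descriptor changes to S solely because vinyl ranks below aryl.

Step 8
Reactants: 13 (S,E)-3-[dimethyl(phenyl)silyl]-1-[3,5-dimethoxy-4-(methoxymethoxy)phenyl]prop-2-en-1-ol; 8 3-(4,4,5,5-tetramethyl-1,3,2-dioxaborolan-2-yl)-2-(trimethylsilyl)phenyl trifluoromethanesulfonate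
Product: 18 2-[(2S,3S)-3-{[dimethyl(phenyl)silyl]methyl}-2-[3,5-dimethoxy-4-(methoxymethoxy)phenyl]-2,3-dihydro-1-benzofuran-7-yl]-4,4,5,5-tetramethyl-1,3,2-dioxaborolane (trans), via potassium alkoxide 14 (not isolated), via borylbenzyne 15 (not isolated), via aryl anion 16 (not isolated), via silyl carbanion 17 (not isolated)
Conditions: KH, THF, 0 °C; then 8 (1.5 equiv), CsF, 18-crown-6, THF, −20 °C to rt; aq. NH4Cl
Reagents that add atoms: none
Why: Proposed new method: fluoride removes the trimethylsilyl group of 8 and triflate leaves, giving aryne 15 between C7a and C3a; the electropositive boron on C7, as the neutral boronate or as its alkoxide ate complex, makes the adjacent aryne carbon C7a the more linear and electrophilic one, so alkoxide 14 bonds there (O1–C7a), in the way amines are known to add next to boron in 3-borylarynes. The aryl anion 16 at C3a then adds to the near carbon of the E-vinylsilane (C3a–C3), a carbometalation favoured because silicon stabilises the resulting carbanion 17, which is protonated by the medium or on quench. The closest known reaction types are ortho-selective nucleophilic additions to 3-borylarynes, aryne O-arylation followed by capture of the aryl anion by a tethered acceptor, and anionic 5-exo cyclisations of aryllithiums onto silyl-activated alkenes; their combination with a chiral allylic alkoxide is new. The dihydrofuran ring closes in the 5-exo-trig mode. C2 is carried over from 13 because no bond at the carbinol carbon is broken, and C3 is set in the ring closure, where an envelope-like transition state with the C2 aryl group pseudo-equatorial places the silylmethyl carbon trans to it. The step needs O-attack at C7a and not C3a (secured by boron), ring closure faster than protonation of 16 (secured by complete deprotonation with KH, which leaves only H2, and an aprotic medium), and no migration of silicon to oxygen (excluded by the E geometry).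

Step 9
Reactants: 18 2-[(2S,3S)-3-{[dimethyl(phenyl)silyl]methyl}-2-[3,5-dimethoxy-4-(methoxymethoxy)phenyl]-2,3-dihydro-1-benzofuran-7-yl]-4,4,5,5-tetramethyl-1,3,2-dioxaborolane
Product: 19 (2S,3S)-3-{[dimethyl(phenyl)silyl]methyl}-2-[3,5-dimethoxy-4-(methoxymethoxy)phenyl]-2,3-dihydro-1-benzofuran-7-ol
Conditions: H2O2 (30%), NaOH (aq), THF, 0 °C
Reagents that add atoms: hydrogen peroxide, OO
Why: Oxidation of the arylboronate by 1,2-migration of the aryl group from boron to oxygen; the alkyl–SiMe2Ph bond is inert to alkaline peroxide without activation of silicon, so only C7 is oxidised.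

Step 10
Reactants: 19 (2S,3S)-3-{[dimethyl(phenyl)silyl]methyl}-2-[3,5-dimethoxy-4-(methoxymethoxy)phenyl]-2,3-dihydro-1-benzofuran-7-ol
Product: 20 {[(2S,3S)-7-methoxy-2-[3,5-dimethoxy-4-(methoxymethoxy)phenyl]-2,3-dihydro-1-benzofuran-3-yl]methyl}(dimethyl)phenylsilane
Conditions: MeI, K2CO3, DMF, rt
Reagents that add atoms: iodomethane, CI
Why: Williamson methylation of the only free hydroxyl; doing this before C9 is oxidised means that no second hydroxyl can be methylated.

Step 11
Reactants: 20 {[(2S,3S)-7-methoxy-2-[3,5-dimethoxy-4-(methoxymethoxy)phenyl]-2,3-dihydro-1-benzofuran-3-yl]methyl}(dimethyl)phenylsilane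
Product: 21 [(2S,3R)-7-methoxy-2-[3,5-dimethoxy-4-(methoxymethoxy)phenyl]-2,3-dihydro-1-benzofuran-3-yl]methanol
Conditions: t-BuOOH, KH, NMP, rt; then Bu4NF, 70 °C
Reagents that add atoms: tert-butyl hydroperoxide, CC(C)(C)OO
Why: Fleming–Tamao oxidation in its nucleophilic form: tert-butylperoxide anion displaces phenyl from silicon and fluoride promotes the shift of C9 from silicon to oxygen; this form is chosen because the electrophilic variants (bromine, mercuric acetate, strong acid) would attack ring C, ring A or the MOM acetal; the descriptor at C3 becomes R only because oxygen replaces silicon on C9.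

Step 12
Reactants: 21 [(2S,3R)-7-methoxy-2-[3,5-dimethoxy-4-(methoxymethoxy)phenyl]-2,3-dihydro-1-benzofuran-3-yl]methanol
Product: 24 [(2S,3R)-7-methoxy-2-[3,5-dimethoxy-4-(methoxymethoxy)phenyl]-5-(4,4,5,5-tetramethyl-1,3,2-dioxaborolan-2-yl)-2,3-dihydro-1-benzofuran-3-yl]methanol, via O-boryl ether 22 (not isolated), via diboryl intermediate 23 (not isolated)
Conditions: HBpin, THF, rt; then B2pin2, [Ir(OMe)(cod)]2 (cat.), 4,4′-di-tert-butyl-2,2′-bipyridine, THF, 60 °C; MeOH
Reagents that add atoms: bis(pinacolato)diboron, CC1(C)OB(OC1(C)C)B1OC(C)(C)C(C)(C)O1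
Why: Iridium-catalysed C–H borylation is governed by sterics, and C5–H is the only arene hydrogen without an ortho substituent (C4–H lies next to the ring fusion, C6–H next to the methoxy group, and the ring C hydrogens are flanked on both sides); the hydroxyl is masked in the flask as its O-boryl ether and freed by methanol.

Step 13
Reactants: 25 propargyl alcohol (prop-2-yn-1-ol)
Product: 26 (E)-3-(tributylstannyl)prop-2-en-1-ol
Conditions: Bu3SnH, AIBN (cat.), toluene, 80 °C; chromatography
Reagents that add atoms: tributyltin hydride, CCCC[SnH](CCCC)CCCC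
Why: Radical hydrostannylation of the terminal alkyne places tin on the terminal carbon and equilibrates towards the E isomer, which is separated from the minor isomers.

Step 14
Reactants: 26 (E)-3-(tributylstannyl)prop-2-en-1-ol
Product: 27 (E)-3-iodoprop-2-en-1-ol
Conditions: I2, CH2Cl2, 0 °C
Reagents that add atoms: iodine, II
Why: Iododestannylation replaces tin by iodine at the same carbon with retention of the alkene geometry.

Step 15
Reactants: 24 [(2S,3R)-7-methoxy-2-[3,5-dimethoxy-4-(methoxymethoxy)phenyl]-5-(4,4,5,5-tetramethyl-1,3,2-dioxaborolan-2-yl)-2,3-dihydro-1-benzofuran-3-yl]methanol; 27 (E)-3-iodoprop-2-en-1-ol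
Product: 28 (E)-3-[(2S,3R)-3-(hydroxymethyl)-7-methoxy-2-[3,5-dimethoxy-4-(methoxymethoxy)phenyl]-2,3-dihydro-1-benzofuran-5-yl]prop-2-en-1-ol
Conditions: Pd(PPh3)4 (cat.), K2CO3, THF/H2O, 60 °C
Reagents that add atoms: none
Why: Suzuki–Miyaura coupling of the arylboronate with the vinyl iodide proceeds with retention of the E geometry; the allylic position is still a free alcohol, which zerovalent palladium does not ionise.

Step 16
Reactants: 29 4-hydroxybenzoic acid
Product: 31 4-(methoxymethoxy)benzoic acid, via methoxymethyl ester 30 (not isolated)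
Conditions: MOMCl, i-Pr2NEt, CH2Cl2, 0 °C to rt; then NaOH, THF/MeOH/H2O, rt; dil. HCl to pH 4
Reagents that add atoms: chloromethyl methyl ether, COCCl
Why: Both acidic groups are alkylated and the far more labile methoxymethyl ester is then saponified selectively, leaving the aryl MOM ether.

Step 17
Reactants: 28 (E)-3-[(2S,3R)-3-(hydroxymethyl)-7-methoxy-2-[3,5-dimethoxy-4-(methoxymethoxy)phenyl]-2,3-dihydro-1-benzofuran-5-yl]prop-2-en-1-ol; 31 4-(methoxymethoxy)benzoic acid
Product: 32 [(2S,3R)-7-methoxy-2-[3,5-dimethoxy-4-(methoxymethoxy)phenyl]-5-[(E)-3-{[4-(methoxymethoxy)benzoyl]oxy}prop-1-en-1-yl]-2,3-dihydro-1-benzofuran-3-yl]methyl 4-(methoxymethoxy)benzoate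
Conditions: 31 (2.4 equiv), EDC·HCl, DMAP, CH2Cl2, 0 °C to rt
Reagents that add atoms: none
Why: Steglich esterification acylates both primary alcohols under neutral conditions that do not ionise the cinnamyl position and need no acid chloride, which would endanger the MOM groups.

Step 18
Reactants: 32 [(2S,3R)-7-methoxy-2-[3,5-dimethoxy-4-(methoxymethoxy)phenyl]-5-[(E)-3-{[4-(methoxymethoxy)benzoyl]oxy}prop-1-en-1-yl]-2,3-dihydro-1-benzofuran-3-yl]methyl 4-(methoxymethoxy)benzoate
Product: 34 quiquesetinerviusin B, [(2S,3R)-2-(4-hydroxy-3,5-dimethoxyphenyl)-5-[(E)-3-(4-hydroxybenzoyloxy)prop-1-en-1-yl]-7-methoxy-2,3-dihydro-1-benzofuran-3-yl]methyl 4-hydroxybenzoate, via tris(trimethylsilyl) ether 33 (not isolated)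
Conditions: Me3SiOTf, 2,2′-bipyridyl, MeCN, 0 °C to rt; then H2O
Reagents that add atoms: none
Why: The bipyridyl-buffered silyl triflate converts aryl MOM ethers into aryl trimethylsilyl ethers, which water hydrolyses; the medium stays close to neutral, so the esters, the cinnamyl C–O bond and the benzylic C2–O1 bond are expected to survive, and no stereocentre is involved.

## Compound list

1 | 3-bromophenol | Oc1cccc(Br)c1 | starting material
2 | 3-bromophenyl N-(propan-2-yl)carbamate | CC(C)NC(=O)Oc1cccc(Br)c1 | intermediate
3 | 3-bromophenyl N-(tert-butyldimethylsilyl)-N-(propan-2-yl)carbamate | CC(C)N(C(=O)Oc1cccc(Br)c1)[Si](C)(C)C(C)(C)C | intermediate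
4 | 3-bromo-2-(trimethylsilyl)phenyl N-(tert-butyldimethylsilyl)-N-(propan-2-yl)carbamate | CC(C)N(C(=O)Oc1cccc(Br)c1[Si](C)(C)C)[Si](C)(C)C(C)(C)C | intermediate
5 | 3-bromo-2-(trimethylsilyl)phenyl N-(propan-2-yl)carbamate | CC(C)NC(=O)Oc1cccc(Br)c1[Si](C)(C)C | intermediate
6 | 3-(4,4,5,5-tetramethyl-1,3,2-dioxaborolan-2-yl)-2-(trimethylsilyl)phenyl N-(propan-2-yl)carbamate | CC(C)NC(=O)Oc1cccc(B2OC(C)(C)C(C)(C)O2)c1[Si](C)(C)C | intermediate
7 | 3-(4,4,5,5-tetramethyl-1,3,2-dioxaborolan-2-yl)-2-(trimethylsilyl)phenol | CC1(C)OB(OC1(C)C)c1cccc(O)c1[Si](C)(C)C | intermediate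
8 | 3-(4,4,5,5-tetramethyl-1,3,2-dioxaborolan-2-yl)-2-(trimethylsilyl)phenyl trifluoromethanesulfonate | CC1(C)OB(OC1(C)C)c1cccc(OS(=O)(=O)C(F)(F)F)c1[Si](C)(C)C | intermediate
9 | syringaldehyde | COc1cc(C=O)cc(OC)c1O | starting material
10 | 3,5-dimethoxy-4-(methoxymethoxy)benzaldehyde | COc1cc(C=O)cc(OC)c1OCOC | intermediate
11 | ethynyl(dimethyl)phenylsilane | C#C[Si](C)(C)c1ccccc1 | starting material
12 | (R)-3-[dimethyl(phenyl)silyl]-1-[3,5-dimethoxy-4-(methoxymethoxy)phenyl]prop-2-yn-1-ol | COc1cc([C@@H](O)C#C[Si](C)(C)c2ccccc2)cc(OC)c1OCOC | intermediate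
13 | (S,E)-3-[dimethyl(phenyl)silyl]-1-[3,5-dimethoxy-4-(methoxymethoxy)phenyl]prop-2-en-1-ol | COc1cc([C@@H](O)/C=C/[Si](C)(C)c2ccccc2)cc(OC)c1OCOC | intermediate
14 | potassium (S,E)-3-[dimethyl(phenyl)silyl]-1-[3,5-dimethoxy-4-(methoxymethoxy)phenyl]prop-2-en-1-olate | COc1cc([C@@H]([O-])/C=C/[Si](C)(C)c2ccccc2)cc(OC)c1OCOC.[K+] | intermediate
15 | 3-(4,4,5,5-tetramethyl-1,3,2-dioxaborolan-2-yl)benzyne | CC1(C)OB(OC1(C)C)C1=CC=CC#C1 | intermediate
16 | potassium 2-{[(1S,2E)-3-[dimethyl(phenyl)silyl]-1-[3,5-dimethoxy-4-(methoxymethoxy)phenyl]prop-2-en-1-yl]oxy}-3-(4,4,5,5-tetramethyl-1,3,2-dioxaborolan-2-yl)benzen-1-ide | COc1cc([C@@H](Oc2c(B3OC(C)(C)C(C)(C)O3)ccc[c-]2)/C=C/[Si](C)(C)c2ccccc2)cc(OC)c1OCOC.[K+] | intermediate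
17 | potassium [(2S,3S)-2-[3,5-dimethoxy-4-(methoxymethoxy)phenyl]-7-(4,4,5,5-tetramethyl-1,3,2-dioxaborolan-2-yl)-2,3-dihydro-1-benzofuran-3-yl][dimethyl(phenyl)silyl]methanide | COc1cc([C@H]2Oc3c(B4OC(C)(C)C(C)(C)O4)cccc3[C@@H]2[CH-][Si](C)(C)c2ccccc2)cc(OC)c1OCOC.[K+] | intermediate
18 | 2-[(2S,3S)-3-{[dimethyl(phenyl)silyl]methyl}-2-[3,5-dimethoxy-4-(methoxymethoxy)phenyl]-2,3-dihydro-1-benzofuran-7-yl]-4,4,5,5-tetramethyl-1,3,2-dioxaborolane (trans) | COc1cc([C@H]2Oc3c(B4OC(C)(C)C(C)(C)O4)cccc3[C@@H]2C[Si](C)(C)c2ccccc2)cc(OC)c1OCOC | intermediate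
19 | (2S,3S)-3-{[dimethyl(phenyl)silyl]methyl}-2-[3,5-dimethoxy-4-(methoxymethoxy)phenyl]-2,3-dihydro-1-benzofuran-7-ol | COc1cc([C@H]2Oc3c(O)cccc3[C@@H]2C[Si](C)(C)c2ccccc2)cc(OC)c1OCOC | intermediate
20 | {[(2S,3S)-7-methoxy-2-[3,5-dimethoxy-4-(methoxymethoxy)phenyl]-2,3-dihydro-1-benzofuran-3-yl]methyl}(dimethyl)phenylsilane | COc1cc([C@H]2Oc3c(OC)cccc3[C@@H]2C[Si](C)(C)c2ccccc2)cc(OC)c1OCOC | intermediate
21 | [(2S,3R)-7-methoxy-2-[3,5-dimethoxy-4-(methoxymethoxy)phenyl]-2,3-dihydro-1-benzofuran-3-yl]methanol | COc1cc([C@H]2Oc3c(OC)cccc3[C@@H]2CO)cc(OC)c1OCOC | intermediate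
22 | 2-{[(2S,3R)-7-methoxy-2-[3,5-dimethoxy-4-(methoxymethoxy)phenyl]-2,3-dihydro-1-benzofuran-3-yl]methoxy}-4,4,5,5-tetramethyl-1,3,2-dioxaborolane | COc1cc([C@H]2Oc3c(OC)cccc3[C@@H]2COB2OC(C)(C)C(C)(C)O2)cc(OC)c1OCOC | intermediate
23 | 2-{[(2S,3R)-7-methoxy-2-[3,5-dimethoxy-4-(methoxymethoxy)phenyl]-5-(4,4,5,5-tetramethyl-1,3,2-dioxaborolan-2-yl)-2,3-dihydro-1-benzofuran-3-yl]methoxy}-4,4,5,5-tetramethyl-1,3,2-dioxaborolane | COc1cc([C@H]2Oc3c(OC)cc(B4OC(C)(C)C(C)(C)O4)cc3[C@@H]2COB2OC(C)(C)C(C)(C)O2)cc(OC)c1OCOC | intermediate
24 | [(2S,3R)-7-methoxy-2-[3,5-dimethoxy-4-(methoxymethoxy)phenyl]-5-(4,4,5,5-tetramethyl-1,3,2-dioxaborolan-2-yl)-2,3-dihydro-1-benzofuran-3-yl]methanol | COc1cc([C@H]2Oc3c(OC)cc(B4OC(C)(C)C(C)(C)O4)cc3[C@@H]2CO)cc(OC)c1OCOC | intermediate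
25 | propargyl alcohol | C#CCO | starting material
26 | (E)-3-(tributylstannyl)prop-2-en-1-ol | CCCC[Sn](CCCC)(CCCC)/C=C/CO | intermediate
27 | (E)-3-iodoprop-2-en-1-ol | OC/C=C/I | intermediate
28 | (E)-3-[(2S,3R)-3-(hydroxymethyl)-7-methoxy-2-[3,5-dimethoxy-4-(methoxymethoxy)phenyl]-2,3-dihydro-1-benzofuran-5-yl]prop-2-en-1-ol | COc1cc([C@H]2Oc3c(OC)cc(/C=C/CO)cc3[C@@H]2CO)cc(OC)c1OCOC | intermediate
29 | 4-hydroxybenzoic acid | O=C(O)c1ccc(O)cc1 | starting material
30 | methoxymethyl 4-(methoxymethoxy)benzoate | COCOC(=O)c1ccc(OCOC)cc1 | intermediate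
31 | 4-(methoxymethoxy)benzoic acid | COCOc1ccc(C(=O)O)cc1 | intermediate
32 | [(2S,3R)-7-methoxy-2-[3,5-dimethoxy-4-(methoxymethoxy)phenyl]-5-[(E)-3-{[4-(methoxymethoxy)benzoyl]oxy}prop-1-en-1-yl]-2,3-dihydro-1-benzofuran-3-yl]methyl 4-(methoxymethoxy)benzoate | COc1cc([C@H]2Oc3c(OC)cc(/C=C/COC(=O)c4ccc(OCOC)cc4)cc3[C@@H]2COC(=O)c2ccc(OCOC)cc2)cc(OC)c1OCOC | intermediate
33 | tris(trimethylsilyl) ether of 34 (all three phenols silylated) | COc1cc([C@H]2Oc3c(OC)cc(/C=C/COC(=O)c4ccc(O[Si](C)(C)C)cc4)cc3[C@@H]2COC(=O)c2ccc(O[Si](C)(C)C)cc2)cc(OC)c1O[Si](C)(C)C | intermediate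
34 | quiquesetinerviusin B | COc1cc([C@H]2Oc3c(OC)cc(/C=C/COC(=O)c4ccc(O)cc4)cc3[C@@H]2COC(=O)c2ccc(O)cc2)cc(OC)c1O | target

## Step count and uncertain steps

Total step count: 18. Longest linear sequence: 12 steps (steps 1 to 4, 8 to 12, 15, 17 and 18, from 3-bromophenol).

**Step 8 (key step, the one step beyond known chemistry).** Several processes can divert it.
- The aryl anion may be quenched before ring closure, most plausibly by internal transfer of the doubly activated C2–H. This would leave an open aryl ether and erode the configuration at C2.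
- Regiocontrol of the O-arylation may be lost if coordination of fluoride to boron changes its directing effect.
- The silicon-stabilised carbanion may undergo 1,3-elimination of the aryloxide (cyclopropane formation) or add to a second aryne.
- The triflate may transfer its sulfonyl group to the alkoxide.

Fallback with known chemistry: it sets out from aldehyde 10. Alkynylation as in step 6 but with the antipodal ligand gives (S)-3-[dimethyl(phenyl)silyl]-1-[3,5-dimethoxy-4-(methoxymethoxy)phenyl]prop-2-yn-1-ol F1. Hydroalumination as in step 7 gives (R,E)-3-[dimethyl(phenyl)silyl]-1-[3,5-dimethoxy-4-(methoxymethoxy)phenyl]prop-2-en-1-ol F2. Mitsunobu etherification of F2 with commercial 2-bromo-6-methoxyphenol (PPh3, DIAD, toluene, 0 °C) inverts the carbinol centre and gives [(1E,3S)-3-(2-bromo-6-methoxyphenoxy)-3-[3,5-dimethoxy-4-(methoxymethoxy)phenyl]prop-1-en-1-yl](dimethyl)phenylsilane F3. Bu3SnH and AIBN in toluene at 80 °C then generate the aryl radical at C3a, which closes 5-exo onto the vinylsilane; the silicon-stabilised radical is reduced and the trans isomer should predominate. The fallback comes back to the route at silane 20, so steps 1 to 4, 9 and 10 are no longer needed. Its own weak point is partial loss of configuration during the Mitsunobu step at an electron-rich benzylic, allylic carbinol.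

**Step 11.** Displacement of phenyl from silicon may be incomplete, or the electron-rich arenes may be degraded by hot basic peroxide. Fallback: it sets out from 20 and replaces nucleophilic by electrophilic activation of silicon, accepting loss of the MOM group. HBF4·OEt2 in CH2Cl2 removes phenyl by ipso-protonation and cleaves the acetal, giving 4-[(2S,3S)-3-{[fluoro(dimethyl)silyl]methyl}-7-methoxy-2,3-dihydro-1-benzofuran-2-yl]-2,6-dimethoxyphenol F4. H2O2, KF and KHCO3 in THF/MeOH oxidise the fluorosilane to 4-[(2S,3R)-3-(hydroxymethyl)-7-methoxy-2,3-dihydro-1-benzofuran-2-yl]-2,6-dimethoxyphenol F5. Phenol-selective alkylation (MOMCl, K2CO3, acetone) returns to the route at 21. If acid opens the C2–O1 bond reversibly, C3 is unaffected and should direct reclosure to the trans isomer.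

**Step 18.** The silyl triflate may ionise the cinnamyl ester or the C2–O1 bond, or the hindered ring C acetal may need forcing. Fallback: it sets out from 24 and removes the acetal before the sensitive chain exists. HCl in MeOH at 0 °C gives 4-[(2S,3R)-3-(hydroxymethyl)-7-methoxy-5-(4,4,5,5-tetramethyl-1,3,2-dioxaborolan-2-yl)-2,3-dihydro-1-benzofuran-2-yl]-2,6-dimethoxyphenol F6. Coupling with 27 as in step 15 gives 4-[(2S,3R)-3-(hydroxymethyl)-5-[(E)-3-hydroxyprop-1-en-1-yl]-7-methoxy-2,3-dihydro-1-benzofuran-2-yl]-2,6-dimethoxyphenol F7. A double Mitsunobu esterification of the two primary alcohols with unprotected acid 29 (PPh3, DIAD, THF, 0 °C) then leads straight to target 34. The carboxyl group is several orders of magnitude more acidic than the phenols and is the expected nucleophile. Steps 16 to 18 are then not needed.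

**Step 2.** The ortho-lithiated bromide may lose LiBr, or the amide base may attack the N-silyl carbamate. Fallback: it sets out from 1 and uses a tertiary carbamate that cannot be attacked at nitrogen and is unmasked by reduction before boron is introduced. ClCONEt2 and K2CO3 in MeCN give 3-bromophenyl N,N-diethylcarbamate F8. LiN(i-Pr)2 with Me3SiCl present (THF, −78 °C) gives 3-bromo-2-(trimethylsilyl)phenyl N,N-diethylcarbamate F9. LiAlH4 (THF, 0 °C to rt) gives 3-bromo-2-(trimethylsilyl)phenol F10. Miyaura borylation of F10 as in step 3 comes back to the route at phenol 7, which is triflated (PhNTf2, Et3N) to 8.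

## Further compounds

F1 | step 8 | (S)-3-[dimethyl(phenyl)silyl]-1-[3,5-dimethoxy-4-(methoxymethoxy)phenyl]prop-2-yn-1-ol | COc1cc([C@H](O)C#C[Si](C)(C)c2ccccc2)cc(OC)c1OCOC
F2 | step 8 | (R,E)-3-[dimethyl(phenyl)silyl]-1-[3,5-dimethoxy-4-(methoxymethoxy)phenyl]prop-2-en-1-ol | COc1cc([C@H](O)/C=C/[Si](C)(C)c2ccccc2)cc(OC)c1OCOC
F3 | step 8 | [(1E,3S)-3-(2-bromo-6-methoxyphenoxy)-3-[3,5-dimethoxy-4-(methoxymethoxy)phenyl]prop-1-en-1-yl](dimethyl)phenylsilane | COc1cc([C@@H](Oc2c(Br)cccc2OC)/C=C/[Si](C)(C)c2ccccc2)cc(OC)c1OCOC
F4 | step 11 | 4-[(2S,3S)-3-{[fluoro(dimethyl)silyl]methyl}-7-methoxy-2,3-dihydro-1-benzofuran-2-yl]-2,6-dimethoxyphenol | COc1cc([C@H]2Oc3c(OC)cccc3[C@@H]2C[Si](C)(C)F)cc(OC)c1O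
F5 | step 11 | 4-[(2S,3R)-3-(hydroxymethyl)-7-methoxy-2,3-dihydro-1-benzofuran-2-yl]-2,6-dimethoxyphenol | COc1cc([C@H]2Oc3c(OC)cccc3[C@@H]2CO)cc(OC)c1O
F6 | step 18 | 4-[(2S,3R)-3-(hydroxymethyl)-7-methoxy-5-(4,4,5,5-tetramethyl-1,3,2-dioxaborolan-2-yl)-2,3-dihydro-1-benzofuran-2-yl]-2,6-dimethoxyphenol | COc1cc([C@H]2Oc3c(OC)cc(B4OC(C)(C)C(C)(C)O4)cc3[C@@H]2CO)cc(OC)c1O
F7 | step 18 | 4-[(2S,3R)-3-(hydroxymethyl)-5-[(E)-3-hydroxyprop-1-en-1-yl]-7-methoxy-2,3-dihydro-1-benzofuran-2-yl]-2,6-dimethoxyphenol | COc1cc([C@H]2Oc3c(OC)cc(/C=C/CO)cc3[C@@H]2CO)cc(OC)c1O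
F8 | step 2 | 3-bromophenyl N,N-diethylcarbamate | CCN(CC)C(=O)Oc1cccc(Br)c1
F9 | step 2 | 3-bromo-2-(trimethylsilyl)phenyl N,N-diethylcarbamate | CCN(CC)C(=O)Oc1cccc(Br)c1[Si](C)(C)C
F10 | step 2 | 3-bromo-2-(trimethylsilyl)phenol | C[Si](C)(C)c1c(O)cccc1Br
A1 | alternative 1 | (4R,5S)-4-{[tert-butyl(dimethyl)silyl]oxymethyl}-5-[3,5-dimethoxy-4-(methoxymethoxy)phenyl]oxolan-2-one (trans) | COc1cc([C@H]2OC(=O)C[C@@H]2CO[Si](C)(C)C(C)(C)C)cc(OC)c1OCOC
A2 | alternative 1 | methyl 3-bromo-2-oxo-2H-pyran-5-carboxylate | COC(=O)C1=COC(=O)C(Br)=C1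
A3 | alternative 1 | methyl (2S,3R)-7-bromo-3-{[tert-butyl(dimethyl)silyl]oxymethyl}-2-[3,5-dimethoxy-4-(methoxymethoxy)phenyl]-2,3-dihydro-1-benzofuran-5-carboxylate (trans) | COc1cc([C@H]2Oc3c(Br)cc(C(=O)OC)cc3[C@@H]2CO[Si](C)(C)C(C)(C)C)cc(OC)c1OCOC
A4 | alternative 2 | methyl 2-[5-bromo-3-methoxy-2-({3,5-dimethoxy-4-[tri(propan-2-yl)silyloxy]phenyl}methoxy)phenyl]-2-diazoacetate | COC(=O)C(=[N+]=[N-])c1cc(Br)cc(OC)c1OCc1cc(OC)c(O[Si](C(C)C)(C(C)C)C(C)C)c(OC)c1
A5 | alternative 2 | methyl (2S,3R)-5-bromo-7-methoxy-2-{3,5-dimethoxy-4-[tri(propan-2-yl)silyloxy]phenyl}-2,3-dihydro-1-benzofuran-3-carboxylate (cis) | COc1cc([C@H]2Oc3c(OC)cc(Br)cc3[C@H]2C(=O)OC)cc(OC)c1O[Si](C(C)C)(C(C)C)C(C)C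
A6 | alternative 3 | (1S,2R)-3-{[tert-butyl(dimethyl)silyl]oxy}-2-(2-iodo-3-methoxyphenyl)-1-[3,5-dimethoxy-4-(methoxymethoxy)phenyl]propan-1-ol | COc1cc([C@@H](O)[C@@H](CO[Si](C)(C)C(C)(C)C)c2cccc(OC)c2I)cc(OC)c1OCOC
A7 | alternative 3 | (2S,3R)-3-{[tert-butyl(dimethyl)silyl]oxymethyl}-7-methoxy-2-[3,5-dimethoxy-4-(methoxymethoxy)phenyl]-2,3-dihydro-1-benzofuran (trans) | COc1cc([C@H]2Oc3c(OC)cccc3[C@@H]2CO[Si](C)(C)C(C)(C)C)cc(OC)c1OCOC
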